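With the rings lettered A (2,4,6-trihydroxyphenyl end) to F (3,4,5-trihydroxyphenyl end), the ten hydroxyls at C3 and C5 of rings A to E lie ortho or para to the crowded ether carbons (C4 of rings A, B, D and E, C6 of ring C). The route carries all ten as formyl groups: these first activate each such carbon as an aryl fluoride for iterative SNAr chain growth from the ring F phenol, and one tenfold Baeyer–Villiger oxidation with formate methanolysis then turns them into the ten aryl C–O bonds. The precursor is therefore a linear six-ring pentaether deca-aldehyde with five spectator methyl ethers, which BBr3 removes at the end.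

Key step: step 12

Remarks on the chemistry:
- Ring numbering: ring A has OMe (later OH) at C1 and the ether oxygen at C4. In rings B, D and E, C1 carries the oxygen toward ring A and C4 the oxygen toward ring F. In ring C, C1 carries the oxygen to ring B, C6 the oxygen to ring D, and C4 carries OMe (later OH).
- Assumption: compounds 1, 9 and 18 are bought. No isolated compound has a stereocentre; the carbinol carbons of the lithium amino alkoxides are transient and racemic.
- From step 12 on, all polyphenols are handled under argon.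

Step 1
Reactants: 1 2-fluoro-5-hydroxybenzaldehyde
Product: 2 2-fluoro-5-[(triisopropylsilyl)oxy]benzaldehyde
Conditions: TIPSCl, imidazole, CH2Cl2, rt
Reagents that add atoms: chlorotriisopropylsilane CC(C)[Si](Cl)(C(C)C)C(C)C
Why: Imidazole-promoted O-silylation of the phenol; the bulky silyl ether protects the oxygen and shields both ring positions next to it from the lithiation that follows.

Step 2
Reactants: 2 2-fluoro-5-[(triisopropylsilyl)oxy]benzaldehyde
Product: 6 2-fluoro-5-[(triisopropylsilyl)oxy]benzene-1,3-dicarbaldehyde, via lithium amino alkoxide 3 (not isolated), via ring-lithiated amino alkoxide 4 (not isolated), via dilithium bis-hemiaminal alkoxide 5 (not isolated)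
Conditions: lithium 4-methylpiperazin-1-ide (N-methylpiperazine, n-BuLi), THF, −78 to −20 °C; s-BuLi, TMEDA, −78 °C; DMF, −78 °C; aq. HCl
Reagents that add atoms: N,N-dimethylformamide CN(C)C=O
Why: In situ protection of the aldehyde as an α-amino alkoxide followed by directed ortho-lithiation at the most acidic free position, the one next to fluorine, and DMF formylation, with acid work-up releasing both aldehydes; the mixture is held at −78 °C so that the ortho-lithio fluoroarene does not lose LiF.

Step 3
Reactants: 6 2-fluoro-5-[(triisopropylsilyl)oxy]benzene-1,3-dicarbaldehyde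
Product: 8 2-fluoro-5-methoxybenzene-1,3-dicarbaldehyde, via cesium phenolate 7 (not isolated)
Conditions: CsF, MeI (large excess), DMF, 0 °C to rt
Reagents that add atoms: iodomethane CI
Why: One-pot fluoride desilylation and Williamson O-methylation; the large excess of MeI should trap the weakly nucleophilic phenolate before it can attack an aryl fluoride.

Step 4
Reactants: 9 2-fluoro-4-methoxyphenol
Product: 10 (2-fluoro-4-methoxyphenoxy)triisopropylsilane
Conditions: TIPSCl, imidazole, CH2Cl2, rt
Reagents that add atoms: chlorotriisopropylsilane CC(C)[Si](Cl)(C(C)C)C(C)C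
Why: O-silylation of the phenol, again with a bulky group that blocks lithiation next to this oxygen.

Step 5
Reactants: 10 (2-fluoro-4-methoxyphenoxy)triisopropylsilane
Product: 13 2-fluoro-6-methoxy-3-[(triisopropylsilyl)oxy]benzaldehyde, via aryllithium 11 (not isolated), via lithium hemiaminal alkoxide 12 (not isolated)
Conditions: n-BuLi, THF, −78 °C; DMF, −78 °C; aq. HCl
Reagents that add atoms: N,N-dimethylformamide CN(C)C=O
Why: Directed ortho-lithiation at the carbon flanked by fluorine and methoxy, the most acidic and doubly coordinated site, followed by DMF formylation.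

Step 6
Reactants: 13 2-fluoro-6-methoxy-3-[(triisopropylsilyl)oxy]benzaldehyde
Product: 17 4-fluoro-2-methoxy-5-[(triisopropylsilyl)oxy]benzene-1,3-dicarbaldehyde, via lithium amino alkoxide 14 (not isolated), via ring-lithiated amino alkoxide 15 (not isolated), via dilithium bis-hemiaminal alkoxide 16 (not isolated)
Conditions: lithium 4-methylpiperazin-1-ide, THF, −78 to −20 °C; s-BuLi, TMEDA, −78 to −40 °C; DMF; aq. HCl
Reagents that add atoms: N,N-dimethylformamide CN(C)C=O
Why: In situ α-amino alkoxide protection, then methoxy-directed ortho-lithiation at the only unshielded ring hydrogen (the other one lies next to the bulky silyloxy group) and DMF formylation; the new aryllithium is not ortho to fluorine, so moderate warming is tolerated.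

Step 7
Reactants: 18 3,4,5-trimethoxyphenol and 6 2-fluoro-5-[(triisopropylsilyl)oxy]benzene-1,3-dicarbaldehyde
Product: 20 dimer phenol E–F 5-hydroxy-2-(3,4,5-trimethoxyphenoxy)benzene-1,3-dicarbaldehyde, via dimer silyl ether 19 (not isolated)
Conditions: NaH, THF then DMF, 0 °C to rt; then AcOH, Bu4NF, THF, 0 °C
Reagents that add atoms: none
Why: SNAr through a Meisenheimer intermediate at the fluorine-bearing carbon flanked by two formyl groups; with sodium as counter-ion the fluoride leaves as insoluble NaF, which should not cleave the hindered aryl silyl ether, and buffered fluoride then frees the ring E phenol in the same flask.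

Step 8
Reactants: 20 dimer phenol E–F and 6 2-fluoro-5-[(triisopropylsilyl)oxy]benzene-1,3-dicarbaldehyde
Product: 22 trimer phenol D–E–F 2-[3,5-diformyl-4-(3,4,5-trimethoxyphenoxy)phenoxy]-5-hydroxybenzene-1,3-dicarbaldehyde, via trimer silyl ether 21 (not isolated)
Conditions: NaH, THF then DMF, 0 °C to rt; then AcOH, Bu4NF, THF, 0 °C
Reagents that add atoms: none
Why: The same SNAr and buffered desilylation; the phenoxide oxygen is unhindered, and the formyl-flanked ether carbon of its own ring is deactivated by the para oxido group, so self-exchange should not compete with fluoride displacement.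

Step 9
Reactants: 22 trimer phenol D–E–F and 17 4-fluoro-2-methoxy-5-[(triisopropylsilyl)oxy]benzene-1,3-dicarbaldehyde
Product: 24 tetramer phenol C–D–E–F (ring C with C1 OH; C3 and C5 CHO; C4 OMe; C6 O to ring D), via tetramer silyl ether 23 (not isolated)
Conditions: NaH, THF then DMF, 0 °C to 40 °C; then AcOH, Bu4NF, THF, 0 °C
Reagents that add atoms: none
Why: SNAr at the fluorine-bearing carbon of 17, activated by one ortho and one para formyl group; fluoride is a far better nucleofuge than the methoxy group on the other doubly activated carbon, and desilylation then frees the ring C phenol.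

Step 10
Reactants: 24 tetramer phenol C–D–E–F and 6 2-fluoro-5-[(triisopropylsilyl)oxy]benzene-1,3-dicarbaldehyde
Product: 26 pentamer phenol B–C–D–E–F (ring B with C1 OH; C3 and C5 CHO; C4 O to ring C C1), via pentamer silyl ether 25 (not isolated)
Conditions: NaH, THF then DMF, 0 °C to 40 °C; then AcOH, Bu4NF, THF, 0 °C
Reagents that add atoms: none
Why: SNAr of the ortho-aryloxy phenoxide of ring C on the doubly ortho-activated fluoride of 6, which again places the crowded ether carbon on the electrophile; desilylation as before.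

Step 11
Reactants: 26 pentamer phenol B–C–D–E–F and 8 2-fluoro-5-methoxybenzene-1,3-dicarbaldehyde
Product: 27 hexamer deca-aldehyde (formyl at C3 and C5 of rings A to E; OMe at ring A C1; at ring C C4; at ring F C3 C4 C5)
Conditions: K2CO3, DMF, rt to 40 °C
Reagents that add atoms: none
Why: Final SNAr of the iteration: the ring B phenoxide displaces the fluoride of 8 flanked by two formyl groups; no silyl group is present, so K2CO3 suffices.

Step 12
Reactants: 27 hexamer deca-aldehyde
Product: 29 hexamer decaphenol pentamethyl ether (OH at C3 and C5 of rings A to E), via deca-formate 28 (not isolated)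
Conditions: mCPBA (dried, excess), CH2Cl2, 0 °C to reflux; Me2S; then HCl (cat.), MeOH, rt, argon
Reagents that add atoms: 3-chloroperbenzoic acid (mCPBA) OOC(=O)c1cccc(Cl)c1
Why: The peracid adds to each formyl group to give a Criegee adduct, and the aryl carbon shifts from carbon to the peroxide oxygen as 3-chlorobenzoate leaves, so each aldehyde becomes an aryl formate; once Me2S has destroyed the excess oxidant, acid-catalysed transesterification with methanol releases the ten phenols. The closest known reaction type is the Baeyer–Villiger (Dakin-type) oxidation of 2-aryloxybenzaldehydes to 2-aryloxyphenols, here run ten times on one molecule. No ring is closed and no stereocentre is formed. The step needs aryl migration to beat hydride migration at all ten sites, and every migrating carbon has an ether oxygen ortho to it (the diaryl ether oxygen at C4 in rings A, B, D and E; the C4 methoxy in ring C, reinforced by the C6 aryloxy ortho to C5 and para to C3). It also needs the oxidant to spare the electron-rich products, which is secured by keeping the new oxygens masked as formates until the peracid is quenched and by running the methanolysis under argon.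

Step 13
Reactants: 29 hexamer decaphenol pentamethyl ether
Product: 30 target CNP0270681.0
Conditions: BBr3 (excess), CH2Cl2, −78 °C to rt; H2O quench, argon
Reagents that add atoms: none
Why: Lewis-acid ether cleavage: BBr3 binds each methoxy oxygen and bromide removes the methyl group by SN2, the diaryl ethers being inert because neither aryl carbon can be displaced; hydrolysis of the aryl borates frees all fifteen hydroxyls.

Compound list
1 | 2-fluoro-5-hydroxybenzaldehyde | O=Cc1cc(O)ccc1F | starting material
2 | 2-fluoro-5-[(triisopropylsilyl)oxy]benzaldehyde | O=Cc1cc(O[Si](C(C)C)(C(C)C)C(C)C)ccc1F | intermediate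
3 | lithium amino alkoxide of 2 (adduct with lithium 4-methylpiperazin-1-ide) | [Li]OC(N1CCN(C)CC1)c1cc(O[Si](C(C)C)(C(C)C)C(C)C)ccc1F | intermediate (not isolated)
4 | ring-lithiated amino alkoxide (lithium ortho to fluorine) | [Li]OC(N1CCN(C)CC1)c1cc(O[Si](C(C)C)(C(C)C)C(C)C)cc([Li])c1F | intermediate (not isolated)
5 | dilithium bis-hemiaminal alkoxide (DMF adduct of 4) | [Li]OC(N1CCN(C)CC1)c1cc(O[Si](C(C)C)(C(C)C)C(C)C)cc(C(O[Li])N(C)C)c1F | intermediate (not isolated)
6 | 2-fluoro-5-[(triisopropylsilyl)oxy]benzene-1,3-dicarbaldehyde (block for rings B, D, E) | O=Cc1cc(O[Si](C(C)C)(C(C)C)C(C)C)cc(C=O)c1F | intermediate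
7 | cesium 4-fluoro-3,5-diformylphenolate | [Cs+].[O-]c1cc(C=O)c(F)c(C=O)c1 | intermediate (not isolated)
8 | 2-fluoro-5-methoxybenzene-1,3-dicarbaldehyde (ring A block) | COc1cc(C=O)c(F)c(C=O)c1 | intermediate
9 | 2-fluoro-4-methoxyphenol | COc1ccc(O)c(F)c1 | starting material
10 | (2-fluoro-4-methoxyphenoxy)triisopropylsilane | COc1ccc(O[Si](C(C)C)(C(C)C)C(C)C)c(F)c1 | intermediate
11 | aryllithium of 10 (lithium between fluorine and methoxy) | COc1ccc(O[Si](C(C)C)(C(C)C)C(C)C)c(F)c1[Li] | intermediate (not isolated)
12 | lithium hemiaminal alkoxide (DMF adduct of 11) | COc1ccc(O[Si](C(C)C)(C(C)C)C(C)C)c(F)c1C(O[Li])N(C)C | intermediate (not isolated)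
13 | 2-fluoro-6-methoxy-3-[(triisopropylsilyl)oxy]benzaldehyde | COc1ccc(O[Si](C(C)C)(C(C)C)C(C)C)c(F)c1C=O | intermediate
14 | lithium amino alkoxide of 13 | COc1ccc(O[Si](C(C)C)(C(C)C)C(C)C)c(F)c1C(O[Li])N1CCN(C)CC1 | intermediate (not isolated)
15 | ring-lithiated amino alkoxide (lithium ortho to methoxy) | COc1c([Li])cc(O[Si](C(C)C)(C(C)C)C(C)C)c(F)c1C(O[Li])N1CCN(C)CC1 | intermediate (not isolated)
16 | dilithium bis-hemiaminal alkoxide (DMF adduct of 15) | COc1c(C(O[Li])N(C)C)cc(O[Si](C(C)C)(C(C)C)C(C)C)c(F)c1C(O[Li])N1CCN(C)CC1 | intermediate (not isolated)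
17 | 4-fluoro-2-methoxy-5-[(triisopropylsilyl)oxy]benzene-1,3-dicarbaldehyde (ring C block) | COc1c(C=O)cc(O[Si](C(C)C)(C(C)C)C(C)C)c(F)c1C=O | intermediate
18 | 3,4,5-trimethoxyphenol (ring F) | COc1cc(O)cc(OC)c1OC | starting material
19 | dimer silyl ether E–F, 5-[(triisopropylsilyl)oxy]-2-(3,4,5-trimethoxyphenoxy)benzene-1,3-dicarbaldehyde | CC(C)[Si](C(C)C)(C(C)C)Oc1cc(C=O)c(Oc2cc(OC)c(OC)c(OC)c2)c(C=O)c1 | intermediate (not isolated)
20 | dimer phenol E–F, 5-hydroxy-2-(3,4,5-trimethoxyphenoxy)benzene-1,3-dicarbaldehyde | Oc1cc(C=O)c(Oc2cc(OC)c(OC)c(OC)c2)c(C=O)c1 | intermediate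
21 | trimer silyl ether D–E–F | CC(C)[Si](C(C)C)(C(C)C)Oc1cc(C=O)c(Oc2cc(C=O)c(Oc3cc(OC)c(OC)c(OC)c3)c(C=O)c2)c(C=O)c1 | intermediate (not isolated)
22 | trimer phenol D–E–F, 2-[3,5-diformyl-4-(3,4,5-trimethoxyphenoxy)phenoxy]-5-hydroxybenzene-1,3-dicarbaldehyde | Oc1cc(C=O)c(Oc2cc(C=O)c(Oc3cc(OC)c(OC)c(OC)c3)c(C=O)c2)c(C=O)c1 | intermediate
23 | tetramer silyl ether C–D–E–F (ring C C1 silyloxy) | CC(C)[Si](C(C)C)(C(C)C)Oc1cc(C=O)c(OC)c(C=O)c1Oc1cc(C=O)c(Oc2cc(C=O)c(Oc3cc(OC)c(OC)c(OC)c3)c(C=O)c2)c(C=O)c1 | intermediate (not isolated)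
24 | tetramer phenol C–D–E–F (ring C C1 OH) | Oc1cc(C=O)c(OC)c(C=O)c1Oc1cc(C=O)c(Oc2cc(C=O)c(Oc3cc(OC)c(OC)c(OC)c3)c(C=O)c2)c(C=O)c1 | intermediate
25 | pentamer silyl ether B–C–D–E–F (ring B C1 silyloxy) | CC(C)[Si](C(C)C)(C(C)C)Oc1cc(C=O)c(Oc2cc(C=O)c(OC)c(C=O)c2Oc2cc(C=O)c(Oc3cc(C=O)c(Oc4cc(OC)c(OC)c(OC)c4)c(C=O)c3)c(C=O)c2)c(C=O)c1 | intermediate (not isolated)
26 | pentamer phenol B–C–D–E–F (ring B C1 OH) | Oc1cc(C=O)c(Oc2cc(C=O)c(OC)c(C=O)c2Oc2cc(C=O)c(Oc3cc(C=O)c(Oc4cc(OC)c(OC)c(OC)c4)c(C=O)c3)c(C=O)c2)c(C=O)c1 | intermediate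
27 | hexamer deca-aldehyde (key-step precursor) | COc1cc(C=O)c(Oc2cc(C=O)c(Oc3cc(C=O)c(OC)c(C=O)c3Oc3cc(C=O)c(Oc4cc(C=O)c(Oc5cc(OC)c(OC)c(OC)c5)c(C=O)c4)c(C=O)c3)c(C=O)c2)c(C=O)c1 | intermediate
28 | hexamer deca-formate | COc1cc(OC=O)c(Oc2cc(OC=O)c(Oc3cc(OC=O)c(OC)c(OC=O)c3Oc3cc(OC=O)c(Oc4cc(OC=O)c(Oc5cc(OC)c(OC)c(OC)c5)c(OC=O)c4)c(OC=O)c3)c(OC=O)c2)c(OC=O)c1 | intermediate (not isolated)
29 | hexamer decaphenol pentamethyl ether (key-step product) | COc1cc(O)c(Oc2cc(O)c(Oc3cc(O)c(OC)c(O)c3Oc3cc(O)c(Oc4cc(O)c(Oc5cc(OC)c(OC)c(OC)c5)c(O)c4)c(O)c3)c(O)c2)c(O)c1 | intermediate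
30 | CNP0270681.0 | Oc1cc(O)c(Oc2cc(O)c(Oc3cc(O)c(O)c(O)c3Oc3cc(O)c(Oc4cc(O)c(Oc5cc(O)c(O)c(O)c5)c(O)c4)c(O)c3)c(O)c2)c(O)c1 | target

Total step count: 13. Longest linear sequence: 9 steps (steps 1, 2, 7, 8, 9, 10, 11, 12, 13).

Steps most likely to fail

Step 12. Hydride migration in place of aryl migration at some of the ten sites, incomplete conversion, or oxidation of ring F or of phenols released too early would give mixtures that cannot be corrected later. The fallback sets out from 27 and replaces the carboxylic peracid by an areneperoxyseleninic acid, generated catalytically from bis(2-nitrophenyl) diselenide and 30% H2O2 in CH2Cl2. This is a known way to aryl formates from benzaldehydes that carboxylic peracids oxidise to acids. The deca-formate 28 is then cleaved with HCl in MeOH as before, and the route is rejoined at 29 (no new compound, F0).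

Step 10. The hindered ortho-aryloxy phenoxide of ring C couples slowly, so silyl transfer from block 6 to phenoxide, or slow silyl loss, may compete and let the chain overgrow; aryl ether exchange at formyl-flanked carbons is a further drain. The fallback changes the relay group to one inert to fluoride and phenoxide. It sets out from 6, which is desilylated with Bu4NF and AcOH to 2-fluoro-5-hydroxybenzene-1,3-dicarbaldehyde F1. Mitsunobu etherification with allyl alcohol (PPh3, DIAD, THF), which avoids a free phenolate, gives 2-fluoro-5-(prop-2-en-1-yloxy)benzene-1,3-dicarbaldehyde F2. SNAr with 24 (K2CO3, DMF) gives the pentamer allyl ether F3, and deallylation with Pd(PPh3)4 and TolSO2Na in THF/MeOH returns to the route at 26.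

Step 6. The methoxy director is buttressed by the neighbouring amino alkoxide, so the lithiation may be sluggish or may stray to the position next to the silyloxy group. The fallback sets the regiochemistry by electrophilic substitution instead. It sets out from 13, which is brominated with NBS in MeCN at the position ortho to methoxy, para to fluorine and meta to formyl, to give 3-bromo-6-fluoro-2-methoxy-5-[(triisopropylsilyl)oxy]benzaldehyde F4. Acetalisation (HC(OMe)3, cat. TsOH, MeOH) gives the bromo dimethyl acetal F5. Bromine–lithium exchange (n-BuLi, THF, −78 °C), DMF and aqueous HCl then return to the route at 17.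

Further compounds
F0 | step 12 | none | none
F1 | step 10 | 2-fluoro-5-hydroxybenzene-1,3-dicarbaldehyde | O=Cc1cc(O)cc(C=O)c1F
F2 | step 10 | 2-fluoro-5-(prop-2-en-1-yloxy)benzene-1,3-dicarbaldehyde | C=CCOc1cc(C=O)c(F)c(C=O)c1
F3 | step 10 | pentamer allyl ether B–C–D–E–F (ring B C1 allyloxy) | C=CCOc1cc(C=O)c(Oc2cc(C=O)c(OC)c(C=O)c2Oc2cc(C=O)c(Oc3cc(C=O)c(Oc4cc(OC)c(OC)c(OC)c4)c(C=O)c3)c(C=O)c2)c(C=O)c1
F4 | step 6 | 3-bromo-6-fluoro-2-methoxy-5-[(triisopropylsilyl)oxy]benzaldehyde | COc1c(Br)cc(O[Si](C(C)C)(C(C)C)C(C)C)c(F)c1C=O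
F5 | step 6 | [3-bromo-2-(dimethoxymethyl)-6-fluoro... bromo dimethyl acetal of F4: 4-bromo-2-(dimethoxymethyl)-1-fluoro-3-methoxy-6-silyloxybenzene] (4-bromo-2-(dimethoxymethyl)-3-fluoro... see SMILES) | COc1c(Br)cc(O[Si](C(C)C)(C(C)C)C(C)C)c(F)c1C(OC)OC
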